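## Retrosynthetic overview

1. Target 18 ⇐ its 5,7-dibenzyl ether 17 by hydrogenolysis in the last step.
2. 17 ⇐ bromoaryl keto aldehyde 16 by cutting C4–C4a. The strategy rests on the C4 carbinol being bonded to aromatic C4a, which is ortho to C8a–O1; O1 already carries C2(Me)2–C3H2, so the CHO carbon of an O1-tethered 3-methylbutanal reaches a C4a–Br bond in a six-membered closure, and a chiral nickel catalyst joins the two electrophilic carbons and sets C4.
3. 16 ⇐ diol 15 ⇐ alkenyl carbinol 13 ⇐ dibromide 10 + 3-phenylpropanal 11 (C8–acyl bond by mono Br/Li exchange). O1 lies para to the C6 methyl, so C8 and C4a are equivalent ortho carbons of a C2-symmetric arene until this step.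
4. 10 ⇐ aryl 1,1-dimethylpropargyl ether 8 (O1–C2 bond from 3-chloro-3-methylbut-1-yne 5) ⇐ phenol 4 ⇐ 2-methylresorcinol 1 (C8a–O1 bond by C–H borylation/oxidation).
5. Ring order: both benzene rings are bought; the pyran ring (O1–C2–C3–C4–C4a–C8a) is the only ring made, in step 10.

Key step: step 10

Assumption: the sense of induction of a chiral nickel catalyst in this closure cannot be predicted with confidence, so the ligand enantiomer that gives (4R) is fixed in a first screening run.

## Route

Step 1
Reactants: 1 2-methylresorcinol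
Product: 2 2-methyl-1,3-bis(triisopropylsilyloxy)benzene
Conditions: TIPSCl (2.3 equiv), imidazole (5 equiv), DMF, rt
Reagents that add atoms: chlorotriisopropylsilane, CC(C)[Si](Cl)(C(C)C)C(C)C
Why: Imidazole-mediated O-silylation of both phenols gives ethers that carry no aromatic C–H of their own, so they cannot compete in the C–H borylation of step 2 (benzyl ethers would), and they can later be exchanged for benzyl with fluoride.

Step 2
Reactants: 2 2-methyl-1,3-bis(triisopropylsilyloxy)benzene
Product: 4 4-methyl-3,5-bis(triisopropylsilyloxy)phenol, via aryl pinacolboronate 3 (not isolated)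
Conditions: [Ir(OMe)(cod)]2 (1.5 mol%), dtbpy (3 mol%), B2pin2 (1.0 equiv), THF, 80 °C; then Oxone, acetone/H2O, 0 °C to rt
Reagents that add atoms: bis(pinacolato)diboron, CC1(C)OB(OC1(C)C)B1OC(C)(C)C(C)(C)O1 (its boryl group stands only in 3); potassium peroxymonosulfate, [K+].[O-]S(=O)(=O)OO (supplies the phenol oxygen)
Why: Sterically governed iridium-catalysed aromatic C–H borylation should take the only ring C–H without an ortho substituent (para to the methyl), and one-pot oxidation of the C–B bond gives the C2-symmetric phenol whose oxygen becomes O1.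

Step 3
Reactants: 4 4-methyl-3,5-bis(triisopropylsilyloxy)phenol; 5 3-chloro-3-methylbut-1-yne
Product: 6 2-methyl-5-(2-methylbut-3-yn-2-yloxy)-1,3-bis(triisopropylsilyloxy)benzene
Conditions: CuCl2 (0.5 mol%), DBU (1.3 equiv), MeCN, −5 to 0 °C
Reagents that add atoms: none
Why: Copper-catalysed O-propargylation of a phenol with a tertiary propargylic chloride is the standard way to form the hindered ArO–CMe2 bond, and at 0 °C no aromatic propargyl Claisen rearrangement should occur.

Step 4
Reactants: 6 2-methyl-5-(2-methylbut-3-yn-2-yloxy)-1,3-bis(triisopropylsilyloxy)benzene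
Product: 8 1,3-bis(benzyloxy)-2-methyl-5-(2-methylbut-3-yn-2-yloxy)benzene, via ammonium diphenoxide 7 (not isolated)
Conditions: TBAF (2.2 equiv), THF, 0 °C; then BnBr (3 equiv), DMF, rt
Reagents that add atoms: tetrabutylammonium fluoride, [F-].CCCC[N+](CCCC)(CCCC)CCCC (its cation stands only in 7); benzyl bromide, BrCc1ccccc1
Why: Fluoride cleaves the two aryl O–Si bonds and the tetrabutylammonium phenoxides are O-benzylated in the same flask (desilylative Williamson etherification), giving benzyl ethers that are small, inert to n-BuLi and nickel(0), and removable without acid.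

Step 5
Reactants: 8 1,3-bis(benzyloxy)-2-methyl-5-(2-methylbut-3-yn-2-yloxy)benzene
Product: 9 1,5-bis(benzyloxy)-2,4-dibromo-6-methyl-3-(2-methylbut-3-yn-2-yloxy)benzene
Conditions: NBS (2.05 equiv), MeCN, 0 °C to rt, dark
Reagents that add atoms: N-bromosuccinimide, O=C1CCC(=O)N1Br
Why: Electrophilic aromatic bromination should occur only at the two equivalent ring C–H positions, each ortho/para to three alkoxy groups, and filling both ortho positions also blocks any later aromatic Claisen rearrangement of the tertiary ether.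

Step 6
Reactants: 9 1,5-bis(benzyloxy)-2,4-dibromo-6-methyl-3-(2-methylbut-3-yn-2-yloxy)benzene
Product: 10 1,5-bis(benzyloxy)-2,4-dibromo-6-methyl-3-(2-methylbut-3-en-2-yloxy)benzene
Conditions: H2 (1 atm), Lindlar catalyst, quinoline, EtOAc, rt, stopped after 1 equiv H2
Reagents that add atoms: none
Why: Lindlar semi-hydrogenation removes the acidic alkyne C–H, which would quench the aryllithium of step 7 and give a competing acetylide, and the poisoned palladium should leave the aryl bromides and benzyl ethers intact.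

Step 7
Reactants: 10 1,5-bis(benzyloxy)-2,4-dibromo-6-methyl-3-(2-methylbut-3-en-2-yloxy)benzene; 11 3-phenylpropanal
Product: 13 rac-1-[2,4-bis(benzyloxy)-5-bromo-3-methyl-6-(2-methylbut-3-en-2-yloxy)phenyl]-3-phenylpropan-1-ol, via aryllithium 12 (not isolated)
Conditions: n-BuLi (1.05 equiv), THF, −78 °C, 15 min; then 11, −78 °C; H2O quench
Reagents that add atoms: n-butyllithium, [Li]CCCC (its lithium stands only in 12)
Why: Bromine–lithium exchange on one of the two equivalent C–Br bonds followed by 1,2-addition to the aldehyde desymmetrises the arene, −78 °C suppressing carbolithiation of the allyl ether and enolisation; the carbinol forms as a racemate, which does not matter because step 9 oxidises it.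

Step 8
Reactants: 13 rac-1-[2,4-bis(benzyloxy)-5-bromo-3-methyl-6-(2-methylbut-3-en-2-yloxy)phenyl]-3-phenylpropan-1-ol
Product: 15 rac-3-[3,5-bis(benzyloxy)-2-bromo-6-(1-hydroxy-3-phenylpropyl)-4-methylphenoxy]-3-methylbutan-1-ol, via alkyl-9-BBN adduct 14 (not isolated)
Conditions: 9-BBN (3 equiv), THF, 0 °C to rt; then aq. NaOH, 30% H2O2, 0 °C to rt
Reagents that add atoms: 9-borabicyclo[3.3.1]nonane, B1C2CCCC1CCC2 (stands only in 14); hydrogen peroxide, OO (supplies the hydroxyl oxygen)
Why: Anti-Markovnikov hydroboration–oxidation with 9-BBN should place boron on the terminal carbon of the monosubstituted alkene next to the quaternary centre, the excess reagent allowing for O-borylation of the free carbinol, while aryl bromide and ethers are inert.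

Step 9
Reactants: 15 rac-3-[3,5-bis(benzyloxy)-2-bromo-6-(1-hydroxy-3-phenylpropyl)-4-methylphenoxy]-3-methylbutan-1-ol
Product: 16 3-[3,5-bis(benzyloxy)-2-bromo-4-methyl-6-(3-phenylpropanoyl)phenoxy]-3-methylbutanal
Conditions: Dess–Martin periodinane (2.6 equiv), NaHCO3, CH2Cl2, 0 °C to rt; Na2S2O3/NaHCO3 work-up, used without delay
Reagents that add atoms: none
Why: Dess–Martin oxidation should convert the primary and the benzylic secondary alcohol in one operation, the bicarbonate buffer keeping acetic acid from ionising the trialkoxybenzylic carbinol and the absence of amine base avoiding β-elimination of the aryloxide from the new β-aryloxy aldehyde.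

Step 10
Reactants: 16 3-[3,5-bis(benzyloxy)-2-bromo-4-methyl-6-(3-phenylpropanoyl)phenoxy]-3-methylbutanal
Product: 17 1-[(4R)-5,7-bis(benzyloxy)-4-hydroxy-2,2,6-trimethyl-3,4-dihydro-2H-chromen-8-yl]-3-phenylpropan-1-one
Conditions: NiBr2·DME (10 mol%), t-Bu-PHOX (12 mol%, enantiomer chosen for the 4R configuration of 17), Mn powder (3 equiv), DMA, 25 °C; pH 7 buffer work-up
Reagents that add atoms: none
Why: Manganese reduces nickel(II) to a ligated nickel(0) that inserts into the C4a–Br bond; the tethered aldehyde then coordinates and undergoes 1,2-insertion into the aryl–nickel bond, and the nickel alkoxide is passed to manganese while nickel is reduced again. The closest known reaction type is the enantioselective nickel-catalysed reductive cyclisation of aryl halides onto tethered ketones (chroman-4-ols, indanols), together with asymmetric nickel-catalysed reductive arylation of aldehydes; the hexasubstituted aryl bromide is the extension. The pyran ring closes by 6-exo-trig attack of C4a on the aldehyde carbon, helped by the gem-dimethyl group at C2. C4 is set by the chiral P,N ligand on nickel, which differentiates the two faces of the coordinated aldehyde during insertion. The step needs aldehyde-over-ketone selectivity and insertion faster than protodebromination or retro-oxa-Michael loss of the aryloxide: the C8 ketone is meta to the nickel-bearing carbon and cannot reach it through any unstrained ring, only the O1 tether delivers a carbonyl in six-membered geometry, and the base-free medium limits elimination.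

Step 11
Reactants: 17 1-[(4R)-5,7-bis(benzyloxy)-4-hydroxy-2,2,6-trimethyl-3,4-dihydro-2H-chromen-8-yl]-3-phenylpropan-1-one
Product: 18 1-[(4R)-4,5,7-trihydroxy-2,2,6-trimethyl-3,4-dihydro-2H-chromen-8-yl]-3-phenylpropan-1-one
Conditions: H2 (1 atm), 10% Pd/C, EtOAc, rt, stopped at complete debenzylation
Reagents that add atoms: none
Why: Hydrogenolysis of aryl benzyl ethers in a neutral, non-protic solvent should be much faster than cleavage of the secondary benzylic C4–O bond or reduction of the hindered aryl ketone, and no bond to C4 is touched, so the (4R) configuration is retained.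

## Compound list

1 | 2-methylresorcinol (2-methylbenzene-1,3-diol) | Cc1c(O)cccc1O | starting material
2 | 2-methyl-1,3-bis(triisopropylsilyloxy)benzene | Cc1c(O[Si](C(C)C)(C(C)C)C(C)C)cccc1O[Si](C(C)C)(C(C)C)C(C)C | intermediate
3 | 2-[4-methyl-3,5-bis(triisopropylsilyloxy)phenyl]-4,4,5,5-tetramethyl-1,3,2-dioxaborolane | Cc1c(O[Si](C(C)C)(C(C)C)C(C)C)cc(B2OC(C)(C)C(C)(C)O2)cc1O[Si](C(C)C)(C(C)C)C(C)C | intermediate (not isolated)
4 | 4-methyl-3,5-bis(triisopropylsilyloxy)phenol | Cc1c(O[Si](C(C)C)(C(C)C)C(C)C)cc(O)cc1O[Si](C(C)C)(C(C)C)C(C)C | intermediate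
5 | 3-chloro-3-methylbut-1-yne | CC(C)(Cl)C#C | starting material
6 | 2-methyl-5-(2-methylbut-3-yn-2-yloxy)-1,3-bis(triisopropylsilyloxy)benzene | Cc1c(O[Si](C(C)C)(C(C)C)C(C)C)cc(OC(C)(C)C#C)cc1O[Si](C(C)C)(C(C)C)C(C)C | intermediate
7 | bis(tetrabutylammonium) 2-methyl-5-(2-methylbut-3-yn-2-yloxy)benzene-1,3-diolate | Cc1c([O-])cc(OC(C)(C)C#C)cc1[O-].CCCC[N+](CCCC)(CCCC)CCCC.CCCC[N+](CCCC)(CCCC)CCCC | intermediate (not isolated)
8 | 1,3-bis(benzyloxy)-2-methyl-5-(2-methylbut-3-yn-2-yloxy)benzene | Cc1c(OCc2ccccc2)cc(OC(C)(C)C#C)cc1OCc1ccccc1 | intermediate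
9 | 1,5-bis(benzyloxy)-2,4-dibromo-6-methyl-3-(2-methylbut-3-yn-2-yloxy)benzene | Cc1c(OCc2ccccc2)c(Br)c(OC(C)(C)C#C)c(Br)c1OCc1ccccc1 | intermediate
10 | 1,5-bis(benzyloxy)-2,4-dibromo-6-methyl-3-(2-methylbut-3-en-2-yloxy)benzene | Cc1c(OCc2ccccc2)c(Br)c(OC(C)(C)C=C)c(Br)c1OCc1ccccc1 | intermediate
11 | 3-phenylpropanal | O=CCCc1ccccc1 | starting material
12 | [2,4-bis(benzyloxy)-5-bromo-3-methyl-6-(2-methylbut-3-en-2-yloxy)phenyl]lithium | Cc1c(OCc2ccccc2)c([Li])c(OC(C)(C)C=C)c(Br)c1OCc1ccccc1 | intermediate (not isolated)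
13 | rac-1-[2,4-bis(benzyloxy)-5-bromo-3-methyl-6-(2-methylbut-3-en-2-yloxy)phenyl]-3-phenylpropan-1-ol (racemic carbinol) | Cc1c(OCc2ccccc2)c(C(O)CCc2ccccc2)c(OC(C)(C)C=C)c(Br)c1OCc1ccccc1 | intermediate
14 | 9-{3-[3,5-bis(benzyloxy)-2-bromo-6-(1-hydroxy-3-phenylpropyl)-4-methylphenoxy]-3-methylbutyl}-9-borabicyclo[3.3.1]nonane (racemic carbinol) | Cc1c(OCc2ccccc2)c(C(O)CCc2ccccc2)c(OC(C)(C)CCB2C3CCCC2CCC3)c(Br)c1OCc1ccccc1 | intermediate (not isolated)
15 | rac-3-[3,5-bis(benzyloxy)-2-bromo-6-(1-hydroxy-3-phenylpropyl)-4-methylphenoxy]-3-methylbutan-1-ol (racemic carbinol) | Cc1c(OCc2ccccc2)c(C(O)CCc2ccccc2)c(OC(C)(C)CCO)c(Br)c1OCc1ccccc1 | intermediate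
16 | 3-[3,5-bis(benzyloxy)-2-bromo-4-methyl-6-(3-phenylpropanoyl)phenoxy]-3-methylbutanal | Cc1c(OCc2ccccc2)c(C(=O)CCc2ccccc2)c(OC(C)(C)CC=O)c(Br)c1OCc1ccccc1 | intermediate
17 | 1-[(4R)-5,7-bis(benzyloxy)-4-hydroxy-2,2,6-trimethyl-3,4-dihydro-2H-chromen-8-yl]-3-phenylpropan-1-one | Cc1c(OCc2ccccc2)c(C(=O)CCc2ccccc2)c2c(c1OCc1ccccc1)[C@H](O)CC(C)(C)O2 | intermediate
18 | 1-[(4R)-4,5,7-trihydroxy-2,2,6-trimethyl-3,4-dihydro-2H-chromen-8-yl]-3-phenylpropan-1-one | Cc1c(O)c(C(=O)CCc2ccccc2)c2c(c1O)[C@H](O)CC(C)(C)O2 | target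

## Step count and risks

Total step count: 11. Longest linear sequence: 11 steps, from 2-methylresorcinol 1 to target 18.

Steps most likely to fail:

1. Step 10. The chiral catalyst may give poor facial selectivity in the aryl-to-carbonyl transfer; oxidative addition at the doubly ortho-substituted C–Br bond may be slow, letting protodebromination or β-elimination of the aryloxide from the aldehyde compete. Fallback: from 16 the ring is closed without stereocontrol by the achiral nickel Barbier-type cyclisation (NiBr2·DME, 2,2′-bipyridine, Zn, DMA) to the racemic chromanol F1. This is oxidised (Dess–Martin periodinane, NaHCO3) to the chroman-4-one F2. Asymmetric transfer hydrogenation with RuCl[(R,R)-TsDPEN](p-cymene) and sodium formate at neutral pH should then reduce only the chromanone carbonyl, the di-ortho-substituted C8 ketone being a poor substrate, and by the usual aryl-ketone model deliver the (4R) alcohol, which is 17.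

2. Step 11. Hydrogenolysis may not stop at the benzyl ethers: the C4–O bond is benzylic to a ring with three oxygen donors, and once the 5-OH is free it can ionise through a quinone-methide-type pathway, leading to C4 deoxygenation or racemisation. Fallback: from 17 the C4 hydroxyl is capped (TBSOTf, 2,6-lutidine, CH2Cl2, −78 °C) as the C4 tert-butyldimethylsilyl ether F3. The benzyl ethers are hydrogenolysed (H2, Pd/C, EtOAc) to the diphenol silyl ether F4, whose bulky non-ionising silyloxy group should resist C–O cleavage. Buffered fluoride (TBAF, AcOH, THF, 0 °C) then releases 18.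

3. Step 9. Oxidation at the crowded benzylic carbinol may be slow, so the aldehyde already formed is exposed for a long time and is partly lost by β-elimination of the aryloxide during reaction and isolation. Fallback: from 13 the carbinol is oxidised alone (Dess–Martin periodinane, NaHCO3), before any aldehyde exists, to the alkenyl ketone F5. Hydroboration with 9-BBN, which should leave the hindered ketone alone, gives the alkyl-9-BBN adduct F6, oxidised in the same flask (NaOH, H2O2) to the keto alcohol F7. A short, cold Dess–Martin oxidation of this single primary alcohol gives 16, which is taken directly into step 10.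

## Further compounds

F1 | step 10 | rac-1-[5,7-bis(benzyloxy)-4-hydroxy-2,2,6-trimethyl-3,4-dihydro-2H-chromen-8-yl]-3-phenylpropan-1-one | Cc1c(OCc2ccccc2)c(C(=O)CCc2ccccc2)c2c(c1OCc1ccccc1)C(O)CC(C)(C)O2
F2 | step 10 | 5,7-bis(benzyloxy)-2,2,6-trimethyl-8-(3-phenylpropanoyl)-2,3-dihydro-4H-chromen-4-one | Cc1c(OCc2ccccc2)c(C(=O)CCc2ccccc2)c2c(c1OCc1ccccc1)C(=O)CC(C)(C)O2
F3 | step 11 | 1-[(4R)-5,7-bis(benzyloxy)-4-(tert-butyldimethylsilyloxy)-2,2,6-trimethyl-3,4-dihydro-2H-chromen-8-yl]-3-phenylpropan-1-one | Cc1c(OCc2ccccc2)c(C(=O)CCc2ccccc2)c2c(c1OCc1ccccc1)[C@H](O[Si](C)(C)C(C)(C)C)CC(C)(C)O2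
F4 | step 11 | 1-[(4R)-4-(tert-butyldimethylsilyloxy)-5,7-dihydroxy-2,2,6-trimethyl-3,4-dihydro-2H-chromen-8-yl]-3-phenylpropan-1-one | Cc1c(O)c(C(=O)CCc2ccccc2)c2c(c1O)[C@H](O[Si](C)(C)C(C)(C)C)CC(C)(C)O2
F5 | step 9 | 1-[2,4-bis(benzyloxy)-5-bromo-3-methyl-6-(2-methylbut-3-en-2-yloxy)phenyl]-3-phenylpropan-1-one | Cc1c(OCc2ccccc2)c(C(=O)CCc2ccccc2)c(OC(C)(C)C=C)c(Br)c1OCc1ccccc1
F6 | step 9 | 9-{3-[3,5-bis(benzyloxy)-2-bromo-4-methyl-6-(3-phenylpropanoyl)phenoxy]-3-methylbutyl}-9-borabicyclo[3.3.1]nonane | Cc1c(OCc2ccccc2)c(C(=O)CCc2ccccc2)c(OC(C)(C)CCB2C3CCCC2CCC3)c(Br)c1OCc1ccccc1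
F7 | step 9 | 1-[2,4-bis(benzyloxy)-5-bromo-6-(4-hydroxy-2-methylbutan-2-yloxy)-3-methylphenyl]-3-phenylpropan-1-one | Cc1c(OCc2ccccc2)c(C(=O)CCc2ccccc2)c(OC(C)(C)CCO)c(Br)c1OCc1ccccc1
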